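**Retrosynthetic overview**
1. Target ⇒ its C15 PMB ether; the γ-lactone and the ten-membered carbocycle are opened together at C6–C7 and O–C12, giving an enal plus a 2-(bromomethyl)enoate (intramolecular Cr(II) Barbier allylation, then lactonisation).
2. Allyl bromide ⇒ Baylis–Hillman homologation (C7–C11) of an α-acyloxy aldehyde; the C8 carbinol comes from a boron aldol (C8–C9).
3. 3(2H)-Furanone ⇒ 2-hydroxy-2-alkynyl ketone by Au-catalysed heterocyclisation with a 1,2-methyl shift (C14 moves from C1 to C10), which relays the carbinol stereocentre to C10.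
4. Ketol ⇒ Sonogashira coupling (C3–C4) of a (Z)-vinyl iodide with the product of a new enantioselective mono-alkynylation of biacetyl (C1–C2).
5. Ring order: furanone first, then the carbocycle and the lactone in one operation.

Assumption: the mono-PMB ether of but-2-yne-1,4-diol and TBS-protected glycolaldehyde are bought as such (protecting-group atoms not counted), the Rh catalyst is used as the enantiomer that delivers the drawn carbinol, and the antipode named for Ipc2BCl is the one expected to give the stated configuration, the mirror-image reagent being used if the sense proves opposite.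

Abbreviations: TBS = tert-butyldimethylsilyl, TMS = trimethylsilyl, PMB = 4-methoxybenzyl, Ipc = isopinocampheyl. Locants C1–C15 are germacrane numbering of the target (C1 ketone, C3 O-bearing furanone carbon, C4=C5, C6/C7 lactone carbons, C8 ester carbon, C10 quaternary carbon, C15 CH2OH).

Step 1
Reactants: 1 4-[(4-methoxybenzyl)oxy]but-2-yn-1-ol
Product: 3 (Z)-3-iodo-4-[(4-methoxybenzyl)oxy]but-2-en-1-ol, via sodium vinylalanate 2 (not isolated)
Conditions: Red-Al (1.3 equiv), THF, 0 °C → rt; then I2, −78 → 0 °C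
Reagents that add atoms: iodine, II
Why: Red-Al reduction of a propargylic alcohol is a hydroxyl-directed trans-hydroalumination that puts aluminium on the distal alkyne carbon in a five-membered chelate, and iodinolysis with retention gives the (Z)-γ-iodoallylic alcohol, so the future C3 substituent on C4 is cis to C6 as the 4Z alkene needs.

Step 2
Reactants: 4 butane-2,3-dione; 5 ethynyltrimethylsilane
Product: 6 (R)-3-hydroxy-3-methyl-5-(trimethylsilyl)pent-4-yn-2-one
Conditions: (iPr-Phebox)Rh(OAc)2(H2O) (3 mol%, the antipode that gives (R)-6), 4 (3 equiv), Et2O, 30 °C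
Reagents that add atoms: none
Why: Proposed new method: enantioface-selective mono-alkynylation of a symmetrical 1,2-diketone under Phebox–Rh(III) catalysis, in which acetate-assisted C–H metalation of 5 gives a Rh–alkynyl, one carbonyl of 4 binds cis to it with the neighbouring acetyl group (playing the part of the ester in a keto ester) turned away from the oxazoline isopropyl groups, 1,2-insertion sets the (R)-carbinol and protonolysis by the next alkyne turns the catalyst over, while the ketol product is too electron-rich to add a second alkyne; the closest known reaction type is the Phebox–Rh direct alkynylation of α-keto esters and trifluoromethyl ketones, which has not been extended to 1,2-diketones.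

Step 3
Reactants: 3 (Z)-3-iodo-4-[(4-methoxybenzyl)oxy]but-2-en-1-ol; 6 (R)-3-hydroxy-3-methyl-5-(trimethylsilyl)pent-4-yn-2-one
Product: 8 (3R,6E)-3,8-dihydroxy-6-{[(4-methoxybenzyl)oxy]methyl}-3-methyloct-6-en-4-yn-2-one, via terminal alkyne 7 (not isolated)
Conditions: PdCl2(PPh3)2 (3 mol%), CuI (6 mol%), CsF (1.5 equiv), Et3N, MeCN–H2O, rt
Reagents that add atoms: none
Why: Fluoride removes the C-silyl group in situ and the liberated terminal alkyne undergoes Sonogashira coupling with the vinyl iodide with retention of alkene geometry, forming C3–C4 under conditions that leave the tertiary ketol untouched.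

Step 4
Reactants: 8 (3R,6E)-3,8-dihydroxy-6-{[(4-methoxybenzyl)oxy]methyl}-3-methyloct-6-en-4-yn-2-one
Product: 10 (3R,6E)-8-(TBSO)-6-(PMBOCH2)-3-methyl-3-(TMSO)oct-6-en-4-yn-2-one, via mono-TBS ether 9 (not isolated)
Conditions: TBSCl (1.05 equiv), imidazole, DMF, 0 °C; then TMSCl (1.5 equiv), rt
Reagents that add atoms: tert-butyldimethylsilyl chloride, CC(C)(C)[Si](C)(C)Cl; chlorotrimethylsilane, C[Si](C)(C)Cl
Why: Silyl ether formation is site-selective because TBSCl/imidazole reacts only with the primary allylic alcohol at 0 °C, after which the small TMSCl caps the tertiary carbinol that would otherwise consume the boron reagent of step 5.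

Step 5
Reactants: 10 (3R,6E)-8-(TBSO)-6-(PMBOCH2)-3-methyl-3-(TMSO)oct-6-en-4-yn-2-one; 11 2-[(tert-butyldimethylsilyl)oxy]acetaldehyde
Product: 15 (2R,5R,8E)-1,10-bis(TBSO)-2,5-dihydroxy-8-(PMBOCH2)-5-methyldec-8-en-6-yn-4-one, via boron enolate 12 (not isolated), via boron aldolate 13 (not isolated), via TMS-protected aldol 14 (not isolated)
Conditions: (−)-Ipc2BCl (1.3 equiv), Et3N, Et2O, −78 → 0 °C; 11, −78 → −20 °C; MeOH, pH 7 buffer, H2O2, 0 °C; then citric acid, MeOH, rt
Reagents that add atoms: none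
Why: Paterson boron aldol reaction, in which Ipc2BCl/Et3N enolises the ketone at its only enolisable position (the C9 methyl) and the chiral boron enolate adds to the Re face of the aldehyde to set 8R under reagent control (the minor C8 epimer is a separable diastereomer), after which oxidative work-up frees the aldol and citric acid/MeOH removes only the tertiary TMS ether.

Step 6
Reactants: 15 (2R,5R,8E)-1,10-bis(TBSO)-2,5-dihydroxy-8-(PMBOCH2)-5-methyldec-8-en-6-yn-4-one
Product: 16 (R)-2-[(R)-3-(TBSO)-2-hydroxypropyl]-5-[(Z)-4-(TBSO)-1-(PMBO)but-2-en-2-yl]-2-methylfuran-3(2H)-one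
Conditions: AuCl3 (5 mol%), CH2Cl2, rt → 38 °C
Reagents that add atoms: none
Why: Gold-catalysed heterocyclisation/1,2-shift domino of a 2-hydroxy-2-alkynyl ketone, in which π-activation of the alkyne triggers 5-endo-dig attack of the ketone oxygen at the alkenyl-stabilised terminus C3 to give a cyclic oxocarbenium ion, the C14 methyl then shifts suprafacially from the carbinol carbon to the adjacent cationic C10 (an α-ketol-type 1,2-alkyl shift driven by C1=O formation) and protodeauration releases the 3(2H)-furanone, so the (R)-carbinol is converted stereospecifically into (R)-C10.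

Step 7
Reactants: 16 (R)-2-[(R)-3-(TBSO)-2-hydroxypropyl]-5-[(Z)-4-(TBSO)-1-(PMBO)but-2-en-2-yl]-2-methylfuran-3(2H)-one; 17 2-methylpropanoyl chloride
Product: 18 (R)-1-(TBSO)-3-[(R)-5-[(Z)-4-(TBSO)-1-(PMBO)but-2-en-2-yl]-2-methyl-3-oxo-2,3-dihydrofuran-2-yl]propan-2-yl 2-methylpropanoate
Conditions: pyridine, DMAP (cat.), CH2Cl2, 0 °C
Reagents that add atoms: none
Why: DMAP-catalysed acylation of the only free hydroxyl installs the C8 isobutyrate with retention, and because the former ketone is now a quaternary ether carbon the new ester cannot undergo β-elimination.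

Step 8
Reactants: 18 (R)-1-(TBSO)-3-[(R)-5-[(Z)-4-(TBSO)-1-(PMBO)but-2-en-2-yl]-2-methyl-3-oxo-2,3-dihydrofuran-2-yl]propan-2-yl 2-methylpropanoate
Product: 19 (R)-1-hydroxy-3-[(R)-5-[(Z)-4-hydroxy-1-(PMBO)but-2-en-2-yl]-2-methyl-3-oxo-2,3-dihydrofuran-2-yl]propan-2-yl 2-methylpropanoate
Conditions: HF·pyridine, pyridine, THF, 0 °C → rt
Reagents that add atoms: none
Why: Fluoride-mediated desilylation cleaves both primary TBS ethers while the PMB ether, the isobutyrate and the furanone are stable to buffered HF, and the diol is used at once to avoid 1,2-acyl migration.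

Step 9
Reactants: 19 (R)-1-hydroxy-3-[(R)-5-[(Z)-4-hydroxy-1-(PMBO)but-2-en-2-yl]-2-methyl-3-oxo-2,3-dihydrofuran-2-yl]propan-2-yl 2-methylpropanoate
Product: 20 (R)-1-[(R)-5-[(Z)-1-(PMBO)-4-oxobut-2-en-2-yl]-2-methyl-3-oxo-2,3-dihydrofuran-2-yl]-3-oxopropan-2-yl 2-methylpropanoate
Conditions: Dess–Martin periodinane (2.6 equiv), CH2Cl2, 0 °C → rt
Reagents that add atoms: none
Why: Dess–Martin oxidation converts both primary alcohols into aldehydes under near-neutral conditions that do not epimerise the α-acyloxy centre C8 or isomerise the (Z)-enal.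

Step 10
Reactants: 20 (R)-1-[(R)-5-[(Z)-1-(PMBO)-4-oxobut-2-en-2-yl]-2-methyl-3-oxo-2,3-dihydrofuran-2-yl]-3-oxopropan-2-yl 2-methylpropanoate; 21 methyl acrylate
Product: 22 methyl (4R)-3-hydroxy-2-methylidene-4-[(2-methylpropanoyl)oxy]-5-[(R)-5-[(Z)-1-(PMBO)-4-oxobut-2-en-2-yl]-2-methyl-3-oxo-2,3-dihydrofuran-2-yl]pentanoate (C3 epimers)
Conditions: 21 (5 equiv), DABCO (0.3 equiv), 1,4-dioxane–H2O (1:1), 0 °C → rt
Reagents that add atoms: none
Why: Morita–Baylis–Hillman reaction in which the DABCO–acrylate zwitterion adds only to the α-acyloxy aliphatic aldehyde, which is far more electrophilic than the β,β-disubstituted enal conjugated to the furanone, and the new C7 carbinol need not be controlled because it is erased in step 11.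

Step 11
Reactants: 22 methyl (4R)-3-hydroxy-2-methylidene-4-[(2-methylpropanoyl)oxy]-5-[(R)-5-[(Z)-1-(PMBO)-4-oxobut-2-en-2-yl]-2-methyl-3-oxo-2,3-dihydrofuran-2-yl]pentanoate (C3 epimers)
Product: 23 methyl (2Z,4R)-2-(bromomethyl)-4-[(2-methylpropanoyl)oxy]-5-[(R)-5-[(Z)-1-(PMBO)-4-oxobut-2-en-2-yl]-2-methyl-3-oxo-2,3-dihydrofuran-2-yl]pent-2-enoate
Conditions: NBS, Me2S, CH2Cl2, −20 → 0 °C
Reagents that add atoms: N-bromosuccinimide, O=C1CCC(=O)N1Br
Why: Corey–Kim-type bromination of the Baylis–Hillman alcohol proceeds by SN2′ displacement of the alkoxysulfonium by bromide, giving the conjugated (Z)-2-(bromomethyl)enoate and converting C7 into the sp2 terminus of the allyl unit.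

Step 12
Reactants: 23 methyl (2Z,4R)-2-(bromomethyl)-4-[(2-methylpropanoyl)oxy]-5-[(R)-5-[(Z)-1-(PMBO)-4-oxobut-2-en-2-yl]-2-methyl-3-oxo-2,3-dihydrofuran-2-yl]pent-2-enoate
Product: 25 (6R,7R,8R,10R)-15-O-(4-methoxybenzyl) ether of the target, via hydroxy ester 24 (not isolated)
Conditions: CrCl2 (6 equiv), THF (3 mM, slow addition), rt; 1 M HCl work-up; then p-TsOH·H2O (cat.), CH2Cl2, rt
Reagents that add atoms: none
Why: Intramolecular Nozaki–Hiyama-type Barbier allylation in which the allylchromium(III) adds through its γ-carbon C7 to the enal in a chair-like transition state held by the tether, the (Z)-enal and the furanone bridge are expected to allow only the approach that places H6 and H7 trans (6R,7R), and the γ-hydroxy ester then closes to the trans-fused α-methylene lactone on acid treatment.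

Step 13
Reactants: 25 (6R,7R,8R,10R)-15-O-(4-methoxybenzyl) ether of the target
Product: 26 [(2Z,4R,8R,9R,11R)-2-(hydroxymethyl)-11-methyl-7-methylidene-6,12-dioxo-5,14-dioxatricyclo[9.2.1.0(4,8)]tetradeca-1(13),2-dien-9-yl] 2-methylpropanoate
Conditions: DDQ (1.5 equiv), CH2Cl2–pH 7 buffer (10:1), 0 °C → rt
Reagents that add atoms: none
Why: Oxidative PMB ether cleavage (DDQ oxidation of the electron-rich arene, then hydrolysis of the oxocarbenium ion) frees the C15 alcohol without touching any stereocentre, the isobutyrate, the enone or the methylene lactone.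

**Compound list**
1 | 4-[(4-methoxybenzyl)oxy]but-2-yn-1-ol | OCC#CCOCc1ccc(OC)cc1 | starting material
2 | sodium 2,2-bis(2-methoxyethoxy)-3-(PMBOCH2)-2,5-dihydro-1,2-oxaluminol-2-uide (cyclic (Z)-vinylalanate) | [Na+].COCCO[Al-]1(OCCOC)OCC=C1COCc1ccc(OC)cc1 | intermediate (not isolated)
3 | (Z)-3-iodo-4-[(4-methoxybenzyl)oxy]but-2-en-1-ol | OC/C=C(\I)COCc1ccc(OC)cc1 | intermediate
4 | butane-2,3-dione | CC(=O)C(C)=O | starting material
5 | ethynyltrimethylsilane | C#C[Si](C)(C)C | starting material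
6 | (R)-3-hydroxy-3-methyl-5-(trimethylsilyl)pent-4-yn-2-one | CC(=O)[C@](C)(O)C#C[Si](C)(C)C | intermediate
7 | (R)-3-hydroxy-3-methylpent-4-yn-2-one | CC(=O)[C@](C)(O)C#C | intermediate (not isolated)
8 | (3R,6E)-3,8-dihydroxy-6-{[(4-methoxybenzyl)oxy]methyl}-3-methyloct-6-en-4-yn-2-one | CC(=O)[C@](C)(O)C#C/C(COCc1ccc(OC)cc1)=C\CO | intermediate
9 | (3R,6E)-8-(TBSO)-3-hydroxy-6-(PMBOCH2)-3-methyloct-6-en-4-yn-2-one | CC(=O)[C@](C)(O)C#C/C(COCc1ccc(OC)cc1)=C\CO[Si](C)(C)C(C)(C)C | intermediate (not isolated)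
10 | (3R,6E)-8-(TBSO)-6-(PMBOCH2)-3-methyl-3-(TMSO)oct-6-en-4-yn-2-one | CC(=O)[C@](C)(O[Si](C)(C)C)C#C/C(COCc1ccc(OC)cc1)=C\CO[Si](C)(C)C(C)(C)C | intermediate
11 | 2-[(tert-butyldimethylsilyl)oxy]acetaldehyde | O=CCO[Si](C)(C)C(C)(C)C | starting material
12 | diisopinocampheylboron enolate of 10 ((3R,6E)-2-(Ipc2BO)-octa-1,6-dien-4-yne) | C=C(OB([C@@H]1C[C@@H]2C[C@H]([C@H]1C)C2(C)C)[C@@H]1C[C@@H]2C[C@H]([C@H]1C)C2(C)C)[C@](C)(O[Si](C)(C)C)C#C/C(COCc1ccc(OC)cc1)=C\CO[Si](C)(C)C(C)(C)C | intermediate (not isolated)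
13 | diisopinocampheylboron aldolate (2-O-BIpc2 derivative of 14) | O=C(C[C@@H](OB([C@@H]1C[C@@H]2C[C@H]([C@H]1C)C2(C)C)[C@@H]1C[C@@H]2C[C@H]([C@H]1C)C2(C)C)CO[Si](C)(C)C(C)(C)C)[C@](C)(O[Si](C)(C)C)C#C/C(COCc1ccc(OC)cc1)=C\CO[Si](C)(C)C(C)(C)C | intermediate (not isolated)
14 | (2R,5R,8E)-1,10-bis(TBSO)-2-hydroxy-8-(PMBOCH2)-5-methyl-5-(TMSO)dec-8-en-6-yn-4-one | O=C(C[C@@H](O)CO[Si](C)(C)C(C)(C)C)[C@](C)(O[Si](C)(C)C)C#C/C(COCc1ccc(OC)cc1)=C\CO[Si](C)(C)C(C)(C)C | intermediate (not isolated)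
15 | (2R,5R,8E)-1,10-bis(TBSO)-2,5-dihydroxy-8-(PMBOCH2)-5-methyldec-8-en-6-yn-4-one | O=C(C[C@@H](O)CO[Si](C)(C)C(C)(C)C)[C@](C)(O)C#C/C(COCc1ccc(OC)cc1)=C\CO[Si](C)(C)C(C)(C)C | intermediate
16 | (R)-2-[(R)-3-(TBSO)-2-hydroxypropyl]-5-[(Z)-4-(TBSO)-1-(PMBO)but-2-en-2-yl]-2-methylfuran-3(2H)-one | C[C@]1(C[C@@H](O)CO[Si](C)(C)C(C)(C)C)OC(=CC1=O)/C(COCc1ccc(OC)cc1)=C\CO[Si](C)(C)C(C)(C)C | intermediate
17 | 2-methylpropanoyl chloride | CC(C)C(Cl)=O | starting material
18 | (R)-1-(TBSO)-3-[(R)-5-[(Z)-4-(TBSO)-1-(PMBO)but-2-en-2-yl]-2-methyl-3-oxo-2,3-dihydrofuran-2-yl]propan-2-yl 2-methylpropanoate | C[C@]1(C[C@@H](OC(=O)C(C)C)CO[Si](C)(C)C(C)(C)C)OC(=CC1=O)/C(COCc1ccc(OC)cc1)=C\CO[Si](C)(C)C(C)(C)C | intermediate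
19 | (R)-1-hydroxy-3-[(R)-5-[(Z)-4-hydroxy-1-(PMBO)but-2-en-2-yl]-2-methyl-3-oxo-2,3-dihydrofuran-2-yl]propan-2-yl 2-methylpropanoate | C[C@]1(C[C@@H](OC(=O)C(C)C)CO)OC(=CC1=O)/C(COCc1ccc(OC)cc1)=C\CO | intermediate
20 | (R)-1-[(R)-5-[(Z)-1-(PMBO)-4-oxobut-2-en-2-yl]-2-methyl-3-oxo-2,3-dihydrofuran-2-yl]-3-oxopropan-2-yl 2-methylpropanoate | C[C@]1(C[C@@H](OC(=O)C(C)C)C=O)OC(=CC1=O)/C(COCc1ccc(OC)cc1)=C\C=O | intermediate
21 | methyl acrylate | C=CC(=O)OC | starting material
22 | methyl (4R)-3-hydroxy-2-methylidene-4-[(2-methylpropanoyl)oxy]-5-[(R)-5-[(Z)-1-(PMBO)-4-oxobut-2-en-2-yl]-2-methyl-3-oxo-2,3-dihydrofuran-2-yl]pentanoate (C3 epimers, centre left undefined) | C[C@]1(C[C@@H](OC(=O)C(C)C)C(O)C(=C)C(=O)OC)OC(=CC1=O)/C(COCc1ccc(OC)cc1)=C\C=O | intermediate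
23 | methyl (2Z,4R)-2-(bromomethyl)-4-[(2-methylpropanoyl)oxy]-5-[(R)-5-[(Z)-1-(PMBO)-4-oxobut-2-en-2-yl]-2-methyl-3-oxo-2,3-dihydrofuran-2-yl]pent-2-enoate | C[C@]1(C[C@@H](OC(=O)C(C)C)/C=C(\CBr)C(=O)OC)OC(=CC1=O)/C(COCc1ccc(OC)cc1)=C\C=O | intermediate
24 | seco-lactone hydroxy ester: ten-membered ring closed, C6–OH free, C7 bears C(=CH2)CO2Me; 6R,7S,8R,10R (7S by CIP only, same geometry as 7R in 25) | O[C@@H]1/C=C(/COCc2ccc(OC)cc2)C2=CC(=O)[C@@](C)(C[C@@H](OC(=O)C(C)C)[C@H]1C(=C)C(=O)OC)O2 | intermediate (not isolated)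
25 | (6R,7R,8R,10R)-15-O-(4-methoxybenzyl) ether of the target | C=C1C(=O)O[C@@H]2/C=C(/COCc4ccc(OC)cc4)C3=CC(=O)[C@@](C)(C[C@@H](OC(=O)C(C)C)[C@@H]12)O3 | intermediate
26 | [(2Z,4R,8R,9R,11R)-2-(hydroxymethyl)-11-methyl-7-methylidene-6,12-dioxo-5,14-dioxatricyclo[9.2.1.0(4,8)]tetradeca-1(13),2-dien-9-yl] 2-methylpropanoate (CNP0176924.3) | C=C1C(=O)O[C@@H]2/C=C(/CO)C3=CC(=O)[C@@](C)(C[C@@H](OC(=O)C(C)C)[C@@H]12)O3 | target

**Step count and risks**
Total steps: 13. Longest linear sequence: 12 (steps 1 and 3–13, or equally 2–13).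

Most likely to fail, first: step 2 (the proposed alkynylation). Biacetyl may give low ee, add a second alkyne or self-condense. The fallback sets out from 5 and comes back at 6. Compound 5 is added to purchased methyl pyruvate by the known catalytic asymmetric alkynylation of α-keto esters (Phebox–Rh, or Zn(OTf)2/amino alcohol), giving methyl (R)-2-hydroxy-2-methyl-4-(trimethylsilyl)but-3-ynoate F1. Treatment of that ester with MeNH(OMe)·HCl and i-PrMgCl in THF at −20 °C gives (R)-2-hydroxy-N-methoxy-N,2-dimethyl-4-(trimethylsilyl)but-3-ynamide F2. MeMgBr in THF at 0 °C converts the Weinreb amide into 6.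

Second: step 10 (Baylis–Hillman reaction on the dialdehyde). The amine may epimerise C8 or isomerise the (Z)-enal before the slow addition is complete. The fallback sets out from 20 and comes back at 22. Methyl propiolate is hydroaluminated with DIBAL-H/NMO in THF at 0 °C to methyl 2-(diisobutylalumanyl)prop-2-enoate F3. This vinylalane is added to 20 at −78 °C, where it attacks the more electrophilic α-acyloxy aldehyde without any amine present, and aqueous work-up gives 22.

Third: step 12 (macrocyclising Barbier allylation). It may give the wrong C6/C7 diastereomer, oligomers, or loss of the C8 isobutyrate from the allylmetal.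

**Further compounds**
F1 | step 2 | methyl (R)-2-hydroxy-2-methyl-4-(trimethylsilyl)but-3-ynoate | COC(=O)[C@](C)(O)C#C[Si](C)(C)C
F2 | step 2 | (R)-2-hydroxy-N-methoxy-N,2-dimethyl-4-(trimethylsilyl)but-3-ynamide | CON(C)C(=O)[C@](C)(O)C#C[Si](C)(C)C
F3 | step 10 | methyl 2-(diisobutylalumanyl)prop-2-enoate | C=C(C(=O)OC)[Al](CC(C)C)CC(C)C
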